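The hexacycle is a propellane. Its indoline, piperidine and dihydrobenzofuran rings share the C4a–C9a bond (β-carboline numbering, primes for the gramine indole), and N9–C9a–C1–N2 is a vicinal diamine. Cutting N9–C9a and N2–C1 together unmasks an exocyclic C9a=C1 methylene on a dihydrobenzofuran fused to 7-methoxy-1-tosylindole. Its only stereocentre, C4a, carries a 2-(tosylamino)phenyl group and a 2-(methoxycarbonylamino)ethyl chain. One palladium-catalysed oxidative diamination should add both nitrogens across this alkene, close the indoline and piperidine rings, and set C9a from C4a. C4a comes from a copper/pybox propargylic etherification, and the methylene comes from a reductive Heck cyclisation.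

Key step: step 14

Assumption: the sense of induction of the pybox ligand in step 10 cannot be predicted safely for this substrate. The (S,S)-ligand is written, and its equally available antipode is used if a pilot run shows the (S)-ether.

Remark on configuration: no bond to C4a is made or broken after step 10. Its descriptor changes from (R) before the key step to (S) after it only because C9a outranks the aryl carbon once it carries N9.

Remarks on design:
- N2 stays an alkyl carbamate on purpose, so that only N9 enters the aminopalladation.
- The oxidant carries pivalate instead of acetate to disfavour C–O bond formation at C1.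
- The leaving group of the copper step is an acetate, because it can be installed without touching the carbamate N–H.
- The tosyl groups are removed before the hydride reduction, so that every late intermediate is one defined compound.

Step 1
Reactants: 1 3-methoxy-4-nitrophenol
Product: 2 4-(benzyloxy)-2-methoxy-1-nitrobenzene
Conditions: BnBr, K2CO3, DMF, 23 → 50 °C
Reagents that add atoms: benzyl bromide, BrCc1ccccc1
Why: Williamson ether synthesis on an acidic nitrophenol gives a benzyl ether that withstands the Grignard reagent of step 2 and leaves later by hydrogenolysis.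

Step 2
Reactants: 2 4-(benzyloxy)-2-methoxy-1-nitrobenzene; 3 vinylmagnesium bromide
Product: 4 5-(benzyloxy)-7-methoxy-1H-indole
Conditions: 3 (3.5 equiv), THF, −40 °C; aq. NH4Cl
Reagents that add atoms: none
Why: In the Bartoli indole synthesis the vinyl Grignard reagent takes the nitroarene through the nitrosoarene and a [3,3]-sigmatropic shift towards the only free ortho carbon, and the ortho-methoxy group that this reaction requires becomes the 7-methoxy group.

Step 3
Reactants: 4 5-(benzyloxy)-7-methoxy-1H-indole
Product: 5 5-(benzyloxy)-7-methoxy-1-tosyl-1H-indole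
Conditions: NaH, TsCl, THF/DMF, 0 → 23 °C
Reagents that add atoms: p-toluenesulfonyl chloride, Cc1ccc(S(=O)(=O)Cl)cc1
Why: N-sulfonylation of the indolyl sodium salt installs a tosyl group that lowers the reactivity of N1' and C3' for the iodination, the copper step and the oxidative key step.

Step 4
Reactants: 5 5-(benzyloxy)-7-methoxy-1-tosyl-1H-indole
Product: 6 7-methoxy-1-tosyl-1H-indol-5-ol
Conditions: H2 (1 atm), 10% Pd/C, EtOAc/EtOH, 23 °C
Reagents that add atoms: none
Why: Catalytic hydrogenolysis cleaves the benzyl aryl ether and leaves the N-tosylindole and the methyl ether untouched.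

Step 5
Reactants: 6 7-methoxy-1-tosyl-1H-indol-5-ol
Product: 7 4-iodo-7-methoxy-1-tosyl-1H-indol-5-ol
Conditions: NIS (1.05 equiv), MeCN, −10 → 0 °C, dark
Reagents that add atoms: N-iodosuccinimide, O=C1CCC(=O)N1I
Why: Electrophilic aromatic iodination should go to C4', which is ortho to the hydroxyl, para to the methoxy group and favoured by bond fixation in 5-hydroxyindoles, whereas C6' is squeezed between two oxygen substituents and C3' is deactivated by the tosyl group.

Step 6
Reactants: 8 2'-nitroacetophenone; 9 paraformaldehyde
Product: 10 1-(2-nitrophenyl)prop-2-en-1-one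
Conditions: (CH2O)n, i-Pr2NH·CF3CO2H (1 equiv), CF3CO2H (0.1 equiv), THF, reflux
Reagents that add atoms: none
Why: Mannich condensation with in situ loss of the amine (direct α-methylenation) is a standard entry from acetophenones to aryl vinyl ketones, and the product is used promptly because it polymerises.

Step 7
Reactants: 10 1-(2-nitrophenyl)prop-2-en-1-one; 11 methyl carbamate
Product: 12 methyl N-[3-(2-nitrophenyl)-3-oxopropyl]carbamate
Conditions: 11 (2 equiv), Tf2NH (10 mol %), MeCN, 23 °C
Reagents that add atoms: none
Why: Brønsted acid-catalysed aza-Michael addition of a carbamate to an enone installs N2 already in the form that later becomes N-methyl.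

Step 8
Reactants: 12 methyl N-[3-(2-nitrophenyl)-3-oxopropyl]carbamate; 13 ethynylmagnesium bromide
Product: 14 methyl N-[3-hydroxy-3-(2-nitrophenyl)pent-4-yn-1-yl]carbamate (racemic)
Conditions: 13 (3 equiv), LaCl3·2LiCl (0.3 equiv), THF, −40 → 0 °C; aq. NH4Cl
Reagents that add atoms: none
Why: 1,2-addition of a weakly basic alkynyl Grignard reagent tolerates the nitroarene at low temperature, the lanthanum salt favours addition over enolisation and retro-Michael loss of the carbamate, and the racemic outcome is harmless because step 10 passes through a planar intermediate.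

Step 9
Reactants: 14 methyl N-[3-hydroxy-3-(2-nitrophenyl)pent-4-yn-1-yl]carbamate (racemic)
Product: 15 5-[(methoxycarbonyl)amino]-3-(2-nitrophenyl)pent-1-yn-3-yl acetate (racemic)
Conditions: Ac2O, Et3N, DMAP (0.2 equiv), CH2Cl2, 23 °C
Reagents that add atoms: acetic anhydride, CC(=O)OC(C)=O
Why: DMAP-catalysed acylation reaches slim tertiary propargylic alcohols while a secondary carbamate N–H stays unacetylated, which a carbonate made through an alkoxide or with Boc2O/DMAP would not guarantee.

Step 10
Reactants: 15 5-[(methoxycarbonyl)amino]-3-(2-nitrophenyl)pent-1-yn-3-yl acetate (racemic); 7 4-iodo-7-methoxy-1-tosyl-1H-indol-5-ol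
Product: 16 methyl N-[(3R)-3-[(4-iodo-7-methoxy-1-tosyl-1H-indol-5-yl)oxy]-3-(2-nitrophenyl)pent-4-yn-1-yl]carbamate
Conditions: Cu(OTf)2 (5 mol %), (S,S)-Ph-pybox [2,6-bis((4S)-4-phenyl-4,5-dihydrooxazol-2-yl)pyridine] (6 mol %), i-Pr2NEt (1.5 equiv), THF, −20 °C
Reagents that add atoms: none
Why: Proposed new method: the copper acetylide of 15 loses acetate to give a planar copper allenylidene, so both enantiomers of 15 converge, and the phenoxide of 7 attacks the propargylic carbon from the face left open by the C2-symmetric pybox pocket, which must tell the flat 2-nitrophenyl group from the CH2CH2NHCO2Me chain and thereby sets C4a as (R), while the neutral carbamate is too weak a nucleophile to intercept the allenylidene; the closest known reactions are the copper/pybox-catalysed enantioselective propargylic etherification of secondary propargylic esters with phenols, the enantioselective amination of ketone-derived tertiary propargylic carbonates, and the racemic copper-catalysed synthesis of tertiary propargyl aryl ethers, and only their combination is new.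

Step 11
Reactants: 16 methyl N-[(3R)-3-[(4-iodo-7-methoxy-1-tosyl-1H-indol-5-yl)oxy]-3-(2-nitrophenyl)pent-4-yn-1-yl]carbamate
Product: 17 (4aR)-3-methylene-2,3-dihydrobenzofuran annulated to 7-methoxy-1-tosylindole (O on C5', C9a on C4'), C4a carrying 2-nitrophenyl and 2-(methoxycarbonylamino)ethyl
Conditions: Pd(OAc)2 (5 mol %), PPh3 (15 mol %), HCO2Na (1.5 equiv), n-Bu4NCl, DMF, 60 °C
Reagents that add atoms: none
Why: In this reductive Heck cyclisation the aryl iodide adds to zerovalent palladium, 5-exo-dig syn-carbopalladation forms C4'–C9a, and hydride transfer from formate to the vinylpalladium gives the exocyclic methylene, which cannot drift into the ring because C4a is quaternary and untouched.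

Step 12
Reactants: 17 nitro methylenedihydrobenzofuran
Product: 18 the same (4aR)-methylenedihydrobenzofuran with 2-aminophenyl on C4a
Conditions: Fe powder, NH4Cl, EtOH/H2O, 70 °C
Reagents that add atoms: none
Why: Béchamp-type nitro reduction under nearly neutral conditions spares the 1,1-disubstituted alkene, the N-tosylindole, the carbamate and the tertiary ether.

Step 13
Reactants: 18 aminophenyl methylenedihydrobenzofuran
Product: 19 diamination precursor: (4aR)-3-methylene-2,3-dihydrobenzofuran annulated to 7-methoxy-1-tosylindole, C4a carrying 2-(tosylamino)phenyl and 2-(methoxycarbonylamino)ethyl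
Conditions: TsCl, pyridine, 0 → 40 °C
Reagents that add atoms: p-toluenesulfonyl chloride, Cc1ccc(S(=O)(=O)Cl)cc1
Why: Sulfonylation of the aniline in pyridine should stop at the monosulfonamide because of the bulky ortho substituent, and the carbamate N–H does not react.

Step 14
Reactants: 19 diamination precursor
Product: 20 (4aS,9aR)-hexacycle with N2-CO2Me, N9-tosyl and N1'-tosyl, C3' unsubstituted
Conditions: Pd(OAc)2 (10 mol %), PhI(OPiv)2 (1.5 equiv), ClCH2CH2Cl, 23 → 40 °C
Reagents that add atoms: none
Why: The acidic sulfonanilide N9–H is deprotonated at divalent palladium and adds to the coordinated C9a=C1 methylene, which places N9 on the fully substituted C9a and palladium on the primary C1; this alkylpalladium has no β-hydrogen, so it persists until PhI(OPiv)2 raises it to tetravalent palladium, and the carbamate N2 then displaces the metal from C1 and returns divalent palladium. The closest known reactions are the palladium-catalysed oxidative intramolecular diaminations of alkenes with hypervalent iodine oxidants, among them the double cyclisation of bis(sulfonamido)stilbenes to bisindolines, in which the two nitrogens also sit on separate tethers. The indoline closes 5-exo-trig (N9–C9a) and the piperidine closes 6-exo-tet (N2–C1). C9a is the only new stereocentre and is controlled by C4a: the aryl ring that carries N9 stands on one face of the flat methylenedihydrobenzofuran and can deliver nitrogen only to that face (cis-fused five-membered rings), which turns C1 towards the face bearing the C4–C3–N2 chain and gives (4aS,9aR). The step needs N9 to react before N2, because N2 could also close a five-membered ring on C9a; this is secured by leaving N2 as an alkyl carbamate, which is far less acidic than the sulfonanilide and a poor partner for aminopalladation under carboxylate conditions. It also needs C–N instead of C–O bond formation at C1, helped by the six-membered intramolecular closure at a neopentyl carbon that a bulky pivalate reaches badly, and it needs the indole to survive, for which N1' stays tosylated.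

Step 15
Reactants: 20 ditosyl hexacycle
Product: 21 (4aS,9aR)-hexacycle with N2-CO2Me and free N9–H and N1'–H
Conditions: Mg turnings, MeOH/THF, ultrasound, 23 °C; aq. NH4Cl
Reagents that add atoms: none
Why: Single-electron reductive cleavage of arylsulfonamides by magnesium in methanol works for N-tosylindoles and N-tosylindolines, the methyl carbamate is inert because methoxide exchange is degenerate, and no stereocentre is affected.

Step 16
Reactants: 21 N2-methoxycarbonyl hexacycle
Product: 22 (4aS,9aR)-N2-methyl hexacycle (the target without its C3' side chain)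
Conditions: LiAlH4, THF, reflux; aq. NaOH work-up
Reagents that add atoms: none
Why: Hydride reduction turns the methyl carbamate into the N-methylamine, while the two N–H groups are only deprotonated and the aryl ethers are inert.

Step 17
Reactants: 22 N2-methyl hexacycle; 23 dimethylmethyleneiminium iodide
Product: 24 target, (4aS,9aR)-configured, with CH2NMe2 on C3'
Conditions: 23 (1.3 equiv), MeCN, 23 → 45 °C; aq. NaHCO3
Reagents that add atoms: none
Why: Mannich aminomethylation takes place at C3', the most nucleophilic carbon of the indole, since attack at the hindered N9 is reversible and N2 is tertiary.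

Compound list
1 | 3-methoxy-4-nitrophenol | COc1cc(O)ccc1[N+](=O)[O-] | starting material
2 | 4-(benzyloxy)-2-methoxy-1-nitrobenzene | COc1cc(OCc2ccccc2)ccc1[N+](=O)[O-] | intermediate
3 | vinylmagnesium bromide | C=C[Mg]Br | starting material
4 | 5-(benzyloxy)-7-methoxy-1H-indole | COc1cc(OCc2ccccc2)cc2cc[nH]c12 | intermediate
5 | 5-(benzyloxy)-7-methoxy-1-tosyl-1H-indole | COc1cc(OCc2ccccc2)cc2ccn(S(=O)(=O)c3ccc(C)cc3)c12 | intermediate
6 | 7-methoxy-1-tosyl-1H-indol-5-ol | COc1cc(O)cc2ccn(S(=O)(=O)c3ccc(C)cc3)c12 | intermediate
7 | 4-iodo-7-methoxy-1-tosyl-1H-indol-5-ol | COc1cc(O)c(I)c2ccn(S(=O)(=O)c3ccc(C)cc3)c12 | intermediate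
8 | 2'-nitroacetophenone | CC(=O)c1ccccc1[N+](=O)[O-] | starting material
9 | paraformaldehyde (written as formaldehyde) | C=O | starting material
10 | 1-(2-nitrophenyl)prop-2-en-1-one | C=CC(=O)c1ccccc1[N+](=O)[O-] | intermediate
11 | methyl carbamate | COC(N)=O | starting material
12 | methyl N-[3-(2-nitrophenyl)-3-oxopropyl]carbamate | COC(=O)NCCC(=O)c1ccccc1[N+](=O)[O-] | intermediate
13 | ethynylmagnesium bromide | C#C[Mg]Br | starting material
14 | methyl N-[3-hydroxy-3-(2-nitrophenyl)pent-4-yn-1-yl]carbamate, racemic | COC(=O)NCCC(O)(C#C)c1ccccc1[N+](=O)[O-] | intermediate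
15 | 5-[(methoxycarbonyl)amino]-3-(2-nitrophenyl)pent-1-yn-3-yl acetate, racemic | COC(=O)NCCC(OC(C)=O)(C#C)c1ccccc1[N+](=O)[O-] | intermediate
16 | (3R)-propargylic aryl ether of 7 | C#C[C@@](CCNC(=O)OC)(Oc1cc(OC)c2c(ccn2S(=O)(=O)c2ccc(C)cc2)c1I)c1ccccc1[N+](=O)[O-] | intermediate
17 | (4aR)-methylenedihydrobenzofuran, 2-nitrophenyl on C4a | COc1cc2c(c3ccn(S(=O)(=O)c4ccc(C)cc4)c13)C(=C)[C@@](CCNC(=O)OC)(O2)c1ccccc1[N+](=O)[O-] | intermediate
18 | (4aR)-methylenedihydrobenzofuran, 2-aminophenyl on C4a | COc1cc2c(c3ccn(S(=O)(=O)c4ccc(C)cc4)c13)C(=C)[C@@](CCNC(=O)OC)(O2)c1ccccc1N | intermediate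
19 | diamination precursor, (4aR), 2-(tosylamino)phenyl on C4a | COc1cc2c(c3ccn(S(=O)(=O)c4ccc(C)cc4)c13)C(=C)[C@@](CCNC(=O)OC)(O2)c1ccccc1NS(=O)(=O)c1ccc(C)cc1 | intermediate
20 | (4aS,9aR)-N2-methoxycarbonyl-N9,N1'-ditosyl hexacycle | COc1cc2c(c3ccn(S(=O)(=O)c4ccc(C)cc4)c13)[C@@]13CN(C(=O)OC)CC[C@]1(O2)c1ccccc1N3S(=O)(=O)c1ccc(C)cc1 | intermediate
21 | (4aS,9aR)-N2-methoxycarbonyl hexacycle, N9–H and N1'–H free | COc1cc2c(c3cc[nH]c13)[C@@]13CN(C(=O)OC)CC[C@]1(O2)c1ccccc1N3 | intermediate
22 | (4aS,9aR)-N2-methyl hexacycle | COc1cc2c(c3cc[nH]c13)[C@@]13CN(C)CC[C@]1(O2)c1ccccc1N3 | intermediate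
23 | dimethylmethyleneiminium iodide | C=[N+](C)C.[I-] | starting material
24 | target CNP0318114.2, (4aS,9aR) | COc1cc2c(c3c(CN(C)C)c[nH]c13)[C@@]13CN(C)CC[C@]1(O2)c1ccccc1N3 | target

Total step count: 17. Longest linear sequence: 13 steps (steps 1–5 and 10–17); the second branch (steps 6–9) joins at step 10.

Steps most likely to fail

1. Step 10 (the labelled step).
What may go wrong: weak facial discrimination between the aryl group and the chain at the allenylidene, slow ionisation of the electron-poor acetate, or proton loss from C4 (elimination) ahead of attack by the hindered phenoxide.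
Fallback with known chemistry: starting from 15 and 7, the ether is made without a chiral ligand (CuCl2·2H2O, DBU, MeCN, 0 °C). This is the established copper-catalysed route to tertiary propargyl aryl ethers, and it gives the racemic ether F1. Preparative chromatography on a chiral stationary phase (supercritical CO2/MeOH, amylose carbamate phase) then separates 16 from its (S)-enantiomer F2, and the route is rejoined at 16.

2. Step 14.
What may go wrong: capture of the tetravalent alkylpalladium by carboxylate (C–O instead of C–N bond formation at C1), aminopalladation through the wrong nitrogen, migration of the electron-rich aryl group from C9a to C1 at the tetravalent stage, or oxidation of the indole.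
Fallback: the two C–N bonds are made one after the other without redox catalysis. Starting from 19, iodoaminocyclisation (I2, NaHCO3, MeCN, 0 °C) should open the iodonium ion at the more substituted C9a with N9, on the only face its tether reaches, to give the iodomethylindoline F3. Deprotonation of the carbamate (NaH, DMF, 23 → 60 °C) then closes the piperidine by N-alkylation. This can be forced because the neopentyl iodide has no β-hydrogen to eliminate. The route is rejoined at 20.

3. Step 11.
What may go wrong: partial reduction of the nitro group by the palladium/formate couple, or intermolecular coupling of the terminal alkyne with the aryl iodide ahead of ring closure.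
Fallback: the order is changed and the ring is closed by a radical. Starting from 16, Fe/NH4Cl reduction gives the aniline F4, and TsCl in pyridine gives the sulfonamide F5. An aryl radical 5-exo-dig cyclisation (Bu3SnH, AIBN, toluene, 80 °C) then forms C4'–C9a and delivers hydrogen to the vinyl radical. The route is rejoined at 19, so 17 and 18 are bypassed.

Further compounds
F1 | step 10 | racemic methyl N-[3-[(4-iodo-7-methoxy-1-tosyl-1H-indol-5-yl)oxy]-3-(2-nitrophenyl)pent-4-yn-1-yl]carbamate | C#CC(CCNC(=O)OC)(Oc1cc(OC)c2c(ccn2S(=O)(=O)c2ccc(C)cc2)c1I)c1ccccc1[N+](=O)[O-]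
F2 | step 10 | (3S)-enantiomer of 16 | C#C[C@](CCNC(=O)OC)(Oc1cc(OC)c2c(ccn2S(=O)(=O)c2ccc(C)cc2)c1I)c1ccccc1[N+](=O)[O-]
F3 | step 14 | (4aS,9aS)-iodomethylindoline: N9-tosylindoline cis-fused to the dihydrobenzofuran, CH2I on C9a, CH2CH2NHCO2Me on C4a | COc1cc2c(c3ccn(S(=O)(=O)c4ccc(C)cc4)c13)[C@@]1(CI)[C@@](CCNC(=O)OC)(O2)c2ccccc2N1S(=O)(=O)c1ccc(C)cc1
F4 | step 11 | (3R)-propargylic aryl ether with 2-aminophenyl | C#C[C@@](CCNC(=O)OC)(Oc1cc(OC)c2c(ccn2S(=O)(=O)c2ccc(C)cc2)c1I)c1ccccc1N
F5 | step 11 | (3R)-propargylic aryl ether with 2-(tosylamino)phenyl | C#C[C@@](CCNC(=O)OC)(Oc1cc(OC)c2c(ccn2S(=O)(=O)c2ccc(C)cc2)c1I)c1ccccc1NS(=O)(=O)c1ccc(C)cc1
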